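**Assumption:** the target has no stereocentres (it is achiral), so there is no enantiomer to select; the only stereocentre in the route (the carbinol of compound 6) is used racemic and is destroyed in the next step.

## Retrosynthetic overview
1. The obvious route (diaryl ether dialdehyde, double Claisen–Schmidt, hydrogenation) is avoided; instead both Ar–CH2 bonds are cut.
2. Key step: a two-fold Heck arylation/redox isomerisation of a diiodo diaryl ether with an aryl vinyl carbinol gives both saturated ketones directly, with no enone and no hydrogenation.
3. The diiodo diaryl ether comes from a Chan–Lam O-arylation that leaves both C–I bonds intact.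
4. The carbinol comes from vinyl Grignard addition to 2,4-dimethoxybenzaldehyde; the last step is global O-demethylation.
5. No rings are formed: all four benzene rings are purchased. Order of assembly: diaryl ether first, then both C3 ketone linkers at once.

## Route

**Step 1**
Reactants: 1, 4-iodo-2-methoxyphenol; 2, 4-iodophenylboronic acid (2 equiv)
Product: 3, 4-iodo-1-(4-iodophenoxy)-2-methoxybenzene
Conditions: Cu(OAc)2 (1 equiv), pyridine (5 equiv), 4 Å MS, CH2Cl2, air, rt, 48 h
Reagents that add atoms: 4-iodophenylboronic acid (2), OB(O)c1ccc(I)cc1 (supplies the 4-iodophenyl group)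
Why: Chan–Evans–Lam oxidative O-arylation runs at room temperature through Cu(II)/Cu(III) and does not insert into aryl C–I bonds, so both iodides survive for the Heck step, and ortho-alkoxy phenols are competent partners.

**Step 2**
Reactants: 4, 2,4-dimethoxybenzaldehyde; 5, vinylmagnesium bromide (1.2 equiv)
Product: 6, 1-(2,4-dimethoxyphenyl)prop-2-en-1-ol (racemic)
Conditions: THF, 0 °C to rt; sat. aq. NH4Cl quench
Reagents that add atoms: vinylmagnesium bromide (5), C=C[Mg]Br (supplies the vinyl group)
Why: Grignard 1,2-addition to a non-enolisable aldehyde; the new carbinol centre is racemic and is removed as the ketone in Step 3. Use 6 promptly and keep it away from acid, since it is an electron-rich benzylic allylic alcohol.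

**Step 3 (key step)**
Reactants: 3, 4-iodo-1-(4-iodophenoxy)-2-methoxybenzene; 6, 1-(2,4-dimethoxyphenyl)prop-2-en-1-ol (3 equiv)
Product: 7, 1-(2,4-dimethoxyphenyl)-3-[4-[4-[3-(2,4-dimethoxyphenyl)-3-oxopropyl]-2-methoxyphenoxy]phenyl]propan-1-one
Conditions: Pd(OAc)2 (10 mol %), n-Bu4NCl (2 equiv), NaHCO3 (5 equiv), degassed DMF, 70 °C, N2
Reagents that add atoms: none beyond reactants 3 and 6
Why: Two-fold Heck–Jeffery arylation of a secondary allylic alcohol (Heck/redox isomerisation): Ar–Pd adds with aryl on the terminal CH2, β-hydride elimination goes toward the carbinol C–H, and the enol tautomerises to the ArCH2CH2C(=O)Ar' ketone, with loss of HI at each end.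

**Step 4**
Reactants: 7, penta-O-methyl derivative of the target
Product: 8, 1-(2,4-dihydroxyphenyl)-3-[4-[4-[3-(2,4-dihydroxyphenyl)-3-oxopropyl]-2-hydroxyphenoxy]phenyl]propan-1-one
Conditions: BBr3 (12 equiv), CH2Cl2, −78 °C to rt, 16 h; then ice/MeOH and aqueous work-up
Reagents that add atoms: none (the five methyl groups leave as MeBr; the phenolic H comes from work-up)
Why: Lewis-acid aryl methyl ether cleavage with BBr3; the 2'-OMe groups are assisted by chelation to the ketone, the guaiacol OMe is easy, and the diaryl ether and saturated ketones are inert to BBr3.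

## Compound list
1 | 4-iodo-2-methoxyphenol | COc1cc(I)ccc1O | starting material
2 | 4-iodophenylboronic acid | OB(O)c1ccc(I)cc1 | starting material
3 | 4-iodo-1-(4-iodophenoxy)-2-methoxybenzene | COc1cc(I)ccc1Oc1ccc(I)cc1 | intermediate
4 | 2,4-dimethoxybenzaldehyde | COc1ccc(C=O)c(OC)c1 | starting material
5 | vinylmagnesium bromide | C=C[Mg]Br | starting material
6 | 1-(2,4-dimethoxyphenyl)prop-2-en-1-ol (racemic) | C=CC(O)c1ccc(OC)cc1OC | intermediate
7 | penta-O-methyl derivative of the target | COc1ccc(C(=O)CCc2ccc(Oc3ccc(CCC(=O)c4ccc(OC)cc4OC)cc3OC)cc2)c(OC)c1 | intermediate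
8 | 1-(2,4-dihydroxyphenyl)-3-[4-[4-[3-(2,4-dihydroxyphenyl)-3-oxopropyl]-2-hydroxyphenoxy]phenyl]propan-1-one | O=C(CCc1ccc(Oc2ccc(CCC(=O)c3ccc(O)cc3O)cc2O)cc1)c1ccc(O)cc1O | target

## Summary
Total steps: 4. Longest linear sequence: 3 (1 → 3 → 7 → 8, or 4 → 6 → 7 → 8).

**Three steps most likely to fail, with fallbacks**

1. **Step 3, double Heck/isomerisation.** Risks are β-hydride elimination the wrong way (giving arylated allylic alcohol), Pd–H isomerisation of 6 to the propiophenone, and a stalled second coupling. Fallback: convert 3 to the bis(pinacol boronate) by Miyaura borylation, oxidise 6 to 1-(2,4-dimethoxyphenyl)prop-2-en-1-one with MnO2, and join them by a two-fold Rh(I)-catalysed Hayashi–Miyaura conjugate addition.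

2. **Step 4, five-fold demethylation.** Risks are incomplete cleavage of the 4'-OMe groups para to the carbonyl and acid-mediated cyclisation of the electron-rich B ring onto the ketone. Fallback: change the protecting-group plan. Demethylate 3 with BBr3 at the diiodide stage, run the Heck step with commercially available 2,4-bis(benzyloxy)benzaldehyde as the carbinol precursor, and finish with neutral hydrogenolysis (H2, Pd/C).

3. **Step 1, Chan–Lam etherification.** Risks are low conversion of the ortho-substituted phenol and boronic acid homocoupling or oxidation by-products. Fallback: SNAr of 1 with 1-fluoro-4-nitrobenzene (K2CO3, DMF), nitro reduction with Fe/NH4Cl (keeps the aryl iodide), then diazotisation/KI (Sandmeyer-type iodination) to give 3.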